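**Retrosynthetic overview**
- The target is 1,7-bis(4-hydroxy-3-methoxyphenyl)heptan-3-one (chain C1–C7, ketone at C3, ring B on C1, ring A on C7). It is achiral and no ring is formed: both guaiacyl rings are bought ready-made in 4-vinylguaiacol, the decarboxylation product of ferulic acid, which is used twice.
- The last step removes two phenol acetates. The key disconnection is C2–C3, read as an anti-Markovnikov hydroacylation: the formyl C–H of a 5-arylpentanal (C3–C7 plus ring A) adds across the vinyl group of O-acetyl-4-vinylguaiacol (C1–C2 plus ring B), with no activating group and no by-product.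
- Enabling feature: the C3 carbonyl carbon lies exactly two sp3 carbons (C2, C1) from ring B, so C1–C2 is a saturated styrene unit. Ring B stabilises a radical at C1 and so steers an acyl radical centred on C3 to C2 only.
- The aldehyde comes from the same styrene: the C6–C7 bond is made by cross-metathesis with pent-4-enal, followed by hydrogenation.

Key step: step 4

Remark on the chemistry: compound 4 is drawn as its E isomer; the alkene geometry does not matter because step 3 removes the double bond.

Step 1
Reactants: 1 2-methoxy-4-vinylphenol (4-vinylguaiacol)
Product: 2 2-methoxy-4-vinylphenyl acetate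
Conditions: Ac2O (1.2 equiv), pyridine (solvent), 0 °C to rt
Reagents that add atoms: acetic anhydride, CC(=O)OC(C)=O
Why: Pyridine-promoted O-acetylation (nucleophilic acyl substitution) of the phenol is fast and leaves the vinyl group alone, and the acetate removes the weak O–H bond and tempers the electron-rich styrene for steps 2 and 4.

Step 2
Reactants: 2 2-methoxy-4-vinylphenyl acetate; 3 pent-4-enal (3 equiv)
Product: 4 2-methoxy-4-[(1E)-5-oxopent-1-en-1-yl]phenyl acetate
Conditions: second-generation Hoveyda–Grubbs catalyst RuCl2(H2IMes)(=CH-C6H4-2-OiPr) (3 mol %), 1,4-benzoquinone (10 mol %), CH2Cl2, 40 °C, argon sweep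
Reagents that add atoms: none
Why: Olefin cross-metathesis of two terminal alkenes, driven by loss of ethene and by the excess of 3, should favour the conjugated E-alkene, tolerates aldehyde and aryl ester, and is kept free of double-bond migration by the benzoquinone.

Step 3
Reactants: 4 2-methoxy-4-[(1E)-5-oxopent-1-en-1-yl]phenyl acetate
Product: 5 2-methoxy-4-(5-oxopentyl)phenyl acetate
Conditions: H2 (1 atm), Pd/C (10 wt %, 3 mol % Pd), EtOAc, rt
Reagents that add atoms: none
Why: Heterogeneous catalytic hydrogenation saturates the styrenyl C=C far faster than it attacks an aliphatic aldehyde or an aryl acetate in a non-alcoholic solvent at atmospheric pressure.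

Step 4
Reactants: 5 2-methoxy-4-(5-oxopentyl)phenyl acetate (1.5 equiv); 2 2-methoxy-4-vinylphenyl acetate (1.0 equiv, 0.1 M)
Product: 8 1,7-bis(4-acetoxy-3-methoxyphenyl)heptan-3-one, via acyl radical 6 (not isolated), via benzylic radical 7 (not isolated)
Conditions: (nBu4N)4[W10O32] (2 mol %), bis(2,4,6-triisopropylphenyl) disulfide (10 mol %), degassed MeCN, 390 nm LED, 25 °C
Reagents that add atoms: none
Why: Photoexcited decatungstate abstracts the formyl hydrogen of 5, the weakest and most hydridic C–H bond on offer, and the nucleophilic sigma-acyl radical 6 adds to the unsubstituted vinyl carbon of 2, which makes the C2–C3 bond and places the spin at C1 as benzylic radical 7. Radical 7 takes a hydrogen atom from the arenethiol that the disulfide delivers in the flask, and the thiyl radical is turned back into thiol by the reduced, protonated polyoxotungstate, so that both cycles close without any stoichiometric reagent and the whole carbon skeleton plus the C3 oxidation level arise in one redox-neutral, by-product-free operation. The closest known reaction type is the decatungstate/disulfide dual-catalytic anti-Markovnikov hydroacylation of styrenes with aldehydes (radical hydroacylation by hydrogen-atom-transfer photocatalysis). No ring is closed and no stereocentre is created. The step needs regioselectivity for the linear ketone, secured by ring B because only attack at the terminal carbon gives a benzylic radical, and chemoselectivity for the formyl hydrogen, secured by the acetates, which remove the weak phenolic O–H bonds and lower the electron density of both rings and of the styrene so that benzylic C–H abstraction and electron-transfer quenching stay minor. Decarbonylation of the primary acyl radical is slow at 25 °C, and oligomerisation of 2 is checked by the fast hydrogen transfer from the thiol and by the excess of 5.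

Step 5
Reactants: 8 1,7-bis(4-acetoxy-3-methoxyphenyl)heptan-3-one
Product: 9 1,7-bis(4-hydroxy-3-methoxyphenyl)heptan-3-one
Conditions: K2CO3 (0.2 equiv), MeOH, argon, 0 °C to rt; then aq. NH4Cl
Reagents that add atoms: none
Why: Carbonate-catalysed transesterification (methanolysis) cleaves the activated aryl acetates under conditions that leave the dialkyl ketone and the methyl ethers untouched, and exclusion of air protects the phenolates.

**Compound list**
1 | 2-methoxy-4-vinylphenol (4-vinylguaiacol) | COc1cc(C=C)ccc1O | starting material
2 | 2-methoxy-4-vinylphenyl acetate | COc1cc(C=C)ccc1OC(C)=O | intermediate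
3 | pent-4-enal | C=CCCC=O | starting material
4 | 2-methoxy-4-[(1E)-5-oxopent-1-en-1-yl]phenyl acetate | COc1cc(/C=C/CCC=O)ccc1OC(C)=O | intermediate
5 | 2-methoxy-4-(5-oxopentyl)phenyl acetate | COc1cc(CCCCC=O)ccc1OC(C)=O | intermediate
6 | 5-(4-acetoxy-3-methoxyphenyl)pentanoyl radical (acyl radical) | COc1cc(CCCC[C]=O)ccc1OC(C)=O | intermediate
7 | 1,7-bis(4-acetoxy-3-methoxyphenyl)-3-oxoheptan-1-yl radical (benzylic radical) | COc1cc(CCCCC(=O)C[CH]c2ccc(OC(C)=O)c(OC)c2)ccc1OC(C)=O | intermediate
8 | 1,7-bis(4-acetoxy-3-methoxyphenyl)heptan-3-one | COc1cc(CCCCC(=O)CCc2ccc(OC(C)=O)c(OC)c2)ccc1OC(C)=O | intermediate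
9 | 1,7-bis(4-hydroxy-3-methoxyphenyl)heptan-3-one | COc1cc(CCCCC(=O)CCc2ccc(O)c(OC)c2)ccc1O | target

Total step count: 5.
Longest linear sequence: 5 steps (1 → 2 → 4 → 5 → 8 → 9); compound 2 enters the sequence twice, in steps 2 and 4.

**Steps most likely to fail**

1. Step 4.
   - What may go wrong: the excited polyoxotungstate may be quenched by electron transfer from the styrene instead of abstracting the formyl hydrogen. The benzylic radical may add to further styrene before it is capped. The thiyl co-catalyst may be drained by thiol–ene addition or by capture of the acyl radical.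
   - Fallback: it sets out from 5 and 2 and returns at 8, making the same bond by two-electron acyl cross-coupling. Aldehyde 5 is oxidised under Pinnick conditions (NaClO2, NaH2PO4, 2-methylbut-2-ene, tBuOH/H2O) to 5-(4-acetoxy-3-methoxyphenyl)pentanoic acid F1. This acid is condensed with 4-methylbenzenethiol (EDC·HCl, cat. DMAP, CH2Cl2) to S-(4-methylphenyl) 5-(4-acetoxy-3-methoxyphenyl)pentanethioate F2. Styrene 2 is hydroborated with 9-BBN-H (THF, rt) to 9-[2-(4-acetoxy-3-methoxyphenyl)ethyl]-9-borabicyclo[3.3.1]nonane F3. Liebeskind–Srogl coupling of F2 with F3 (Pd(PPh3)4, copper thiophene-2-carboxylate Cu(O2CC4H3S), Cs2CO3, THF, 45 °C) should give 8. Any acetate lost to the carbonate is harmless, because step 5 removes both.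

2. Step 2.
   - What may go wrong: homodimerisation of both terminal alkenes and double-bond migration induced by ruthenium hydride may erode the cross-product.
   - Fallback: it sets out from 3 and returns at 4, replacing metathesis by arylation of the alkene. Commercial 4-iodo-2-methoxyphenol is acetylated (Ac2O, pyridine) to 4-iodo-2-methoxyphenyl acetate F4. A Mizoroki–Heck reaction of F4 with 3 (Pd(OAc)2, nBu4NCl, NaHCO3, DMF, 50 °C) should give 4. Linear double-bond positional isomers formed by chain-walking converge on 5 in step 3.

3. Step 3.
   - What may go wrong: partial reduction of the formyl group, or its loss by decarbonylation on palladium, may accompany saturation of the alkene.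
   - Fallback: it sets out from 2 and returns at 5, unveiling the aldehyde only after the hydrogenation. Cross-metathesis of 2 with pent-4-en-1-ol, under the conditions of step 2, gives 4-[(1E)-5-hydroxypent-1-en-1-yl]-2-methoxyphenyl acetate F5. Hydrogenation (H2, Pd/C, EtOAc) gives 4-(5-hydroxypentyl)-2-methoxyphenyl acetate F6. Oxidation with Dess–Martin periodinane (CH2Cl2, rt) gives 5.

**Further compounds**
F1 | step 4 | 5-(4-acetoxy-3-methoxyphenyl)pentanoic acid | COc1cc(CCCCC(=O)O)ccc1OC(C)=O
F2 | step 4 | S-(4-methylphenyl) 5-(4-acetoxy-3-methoxyphenyl)pentanethioate | COc1cc(CCCCC(=O)Sc2ccc(C)cc2)ccc1OC(C)=O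
F3 | step 4 | 9-[2-(4-acetoxy-3-methoxyphenyl)ethyl]-9-borabicyclo[3.3.1]nonane | COc1cc(CCB2C3CCCC2CCC3)ccc1OC(C)=O
F4 | step 2 | 4-iodo-2-methoxyphenyl acetate | COc1cc(I)ccc1OC(C)=O
F5 | step 3 | 4-[(1E)-5-hydroxypent-1-en-1-yl]-2-methoxyphenyl acetate | COc1cc(/C=C/CCCO)ccc1OC(C)=O
F6 | step 3 | 4-(5-hydroxypentyl)-2-methoxyphenyl acetate | COc1cc(CCCCCO)ccc1OC(C)=O
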